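**Plan**

- Retrosynthetic cuts: the two O–benzyl bonds (last step), the C4 carbonyl back to a C3=C4 alkene, C3–H back to C3–CHO, and then O1–C2 and C3–C4 together. This splits the chromene into a ring-A salicylaldehyde and a ring-B cinnamaldehyde.
- Enabling feature: O1–C2 and C3–C4 are the only two bonds between ring A and the C2–C3 unit, and ring A drawn as a benzaldehyde has one free phenol (future O1 on C8a) ortho to the formyl carbon (future C4).
- Forward order: ring-A aldehyde (4 steps), ring-B enal (2 steps), one domino step that closes the pyran ring (ring C), then decarbonylation, hydration, oxidation and global hydrogenolysis.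
- Protecting-group choice: the future C5 oxygen is demethylated by formyl-directed chelation while the material is still achiral and carried as a benzyl ether, so no Lewis acid touches the finished flavanone.
- Stereochemistry: C2 is the only stereocentre; it is set in the annulation by an (S)-diphenylprolinol silyl ether catalyst and afterwards meets neither strong acid nor base.

Key step: step 7

Assumption: the sense of induction follows the usual steric-shielding model for diarylprolinol silyl ether iminium ions, so the (S)-catalyst should give the 2R chromene aldehyde; the (R)-catalyst is equally available.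
Assumption: 1,2,3,4-tetramethoxybenzene, 2-hydroxy-6-methoxybenzaldehyde and (1,3-dioxolan-2-ylmethyl)triphenylphosphonium bromide are taken as purchasable.

**Route**

Step 1
Reactants: 1 1,2,3,4-tetramethoxybenzene
Product: 4 2,3,4,5-tetramethoxyphenol, via aryllithium 2 (not isolated), via lithium aryltrimethoxyborate 3 (not isolated)
Conditions: n-BuLi, TMEDA, THF, 0 °C; B(OMe)3, −78 °C → rt; AcOH, 30% aq. H2O2, 0 °C → rt
Reagents that add atoms: hydrogen peroxide, OO
Why: Directed ortho-lithiation (the two ring C–H bonds are equivalent and each lies next to a methoxy group), trapping with trimethyl borate and oxidative 1,2-migration of the aryl group from boron to oxygen is the standard lithiation–borylation–oxidation route from an arene C–H to a phenol, and it places the hydroxyl group where lithium sat.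

Step 2
Reactants: 4 2,3,4,5-tetramethoxyphenol
Product: 5 2-hydroxy-3,4,5,6-tetramethoxybenzaldehyde
Conditions: MgCl2, Et3N, (CH2O)n, MeCN, reflux
Reagents that add atoms: paraformaldehyde (as formaldehyde), C=O
Why: Magnesium phenoxide-directed ortho-formylation (Casnati–Skattebøl reaction) delivers formaldehyde to the ortho carbon through a chelate and oxidises the resulting benzylic alkoxide by hydride transfer to a second formaldehyde, and since the phenol has only one unsubstituted ring carbon, which is ortho to the hydroxyl group, a single salicylaldehyde can form.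

Step 3
Reactants: 5 2-hydroxy-3,4,5,6-tetramethoxybenzaldehyde
Product: 6 2,6-dihydroxy-3,4,5-trimethoxybenzaldehyde
Conditions: BCl3 (3 equiv), CH2Cl2, −78 °C → rt; aqueous work-up
Reagents that add atoms: none
Why: Chelation-controlled Lewis-acid ether cleavage, in which boron held between the formyl oxygen and the flanking methoxy oxygen activates that methyl group for chloride attack while the three methoxy groups remote from the carbonyl are not activated, should give the symmetric dihydroxy aldehyde and so unmask the future C5 oxygen before any stereocentre exists.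

Step 4
Reactants: 6 2,6-dihydroxy-3,4,5-trimethoxybenzaldehyde
Product: 7 2-(benzyloxy)-6-hydroxy-3,4,5-trimethoxybenzaldehyde
Conditions: BnBr (1.0 equiv), K2CO3 (1.0 equiv), DMF, 0 °C → rt
Reagents that add atoms: benzyl bromide, BrCc1ccccc1
Why: Williamson ether synthesis on a substrate whose two hydroxyl groups are equivalent by symmetry can give only one mono-ether, and the remaining hydroxyl group, locked in a hydrogen bond to the formyl oxygen, is too poorly nucleophilic to be benzylated quickly.

Step 5
Reactants: 8 2-hydroxy-6-methoxybenzaldehyde
Product: 9 2-(benzyloxy)-6-methoxybenzaldehyde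
Conditions: BnBr, K2CO3, DMF, rt
Reagents that add atoms: benzyl bromide, BrCc1ccccc1
Why: Williamson ether synthesis of the only phenol present masks the ring-B oxygen, which would otherwise act as a second oxa-Michael donor in step 7, as a benzyl ether that leaves together with the other benzyl group in the last step.

Step 6
Reactants: 9 2-(benzyloxy)-6-methoxybenzaldehyde; 10 (1,3-dioxolan-2-ylmethyl)triphenylphosphonium bromide
Product: 12 (E)-3-[2-(benzyloxy)-6-methoxyphenyl]prop-2-enal, via vinyl dioxolane 11 (not isolated)
Conditions: t-BuOK, THF, 0 °C → rt; then 1 M aq. HCl, THF, rt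
Reagents that add atoms: water, O
Why: Wittig olefination with an acetal-masked formylmethylene ylide followed by acetal hydrolysis is a two-carbon homologation that cannot over-homologate, because the new aldehyde stays masked until the ylide is consumed, and the aqueous acid should equilibrate the alkene to the conjugated E isomer.

Step 7
Reactants: 7 2-(benzyloxy)-6-hydroxy-3,4,5-trimethoxybenzaldehyde; 12 (E)-3-[2-(benzyloxy)-6-methoxyphenyl]prop-2-enal
Product: 13 (R)-5-(benzyloxy)-2-[2-(benzyloxy)-6-methoxyphenyl]-6,7,8-trimethoxy-2H-chromene-3-carbaldehyde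
Conditions: (S)-2-[diphenyl(trimethylsilyloxy)methyl]pyrrolidine (20 mol %), 2-nitrobenzoic acid (20 mol %), 4 Å molecular sieves, toluene, 0 °C → rt
Reagents that add atoms: none
Why: The amine condenses with enal 12 to an (E)-iminium ion, the single free phenol of 7 adds to its β-carbon (O1–C2), the resulting enamine attacks the ortho formyl group (C3–C4), and E1cB dehydration followed by hydrolysis releases 13 and the catalyst. The closest known reaction type is the secondary-amine-catalysed asymmetric oxa-Michael–aldol condensation of salicylaldehydes with cinnamaldehydes to 2-aryl-2H-chromene-3-carbaldehydes. The pyran ring (ring C) closes in the aldol event in the 6-exo-trig mode, the enamine carbon C3 attacking a carbonyl group whose oxygen lies outside the ring being formed. C2 is controlled by the catalyst: the diphenyl(trimethylsilyloxy)methyl group of the (S)-pyrrolidine shields one face of the s-trans iminium ion, so the phenol should add to the open face, which gives 2R in 13 (C3 outranks the aryl group there) and corresponds to 2S in the target. The step needs chemoselectivity, secured because 7 has one free phenol and one non-enolisable formyl group so that only one annulation in one orientation is possible, and it needs the reversible oxa-Michael adduct to be trapped before it equilibrates, secured by the intramolecular six-membered aldol and the irreversible loss of water, both assisted by the acid co-catalyst and the sieves.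

Step 8
Reactants: 13 (R)-5-(benzyloxy)-2-[2-(benzyloxy)-6-methoxyphenyl]-6,7,8-trimethoxy-2H-chromene-3-carbaldehyde
Product: 14 (S)-5-(benzyloxy)-2-[2-(benzyloxy)-6-methoxyphenyl]-6,7,8-trimethoxy-2H-chromene
Conditions: RhCl(PPh3)3 (1.1 equiv), toluene, 90 °C, argon, dark
Reagents that add atoms: none
Why: Tsuji–Wilkinson decarbonylation (oxidative addition of the formyl C–H bond to monovalent rhodium, de-insertion of CO and C–H reductive elimination) replaces CHO by H with retention at the alkene carbon, as known for α-substituted cinnamaldehydes, and C2 takes no part, its descriptor changing from R to S only because C3 loses priority.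

Step 9
Reactants: 14 (S)-5-(benzyloxy)-2-[2-(benzyloxy)-6-methoxyphenyl]-6,7,8-trimethoxy-2H-chromene
Product: 15 (2S,4RS)-5-(benzyloxy)-2-[2-(benzyloxy)-6-methoxyphenyl]-6,7,8-trimethoxychroman-4-ol (mixture of C4 epimers)
Conditions: Co(acac)2 (20 mol %), PhSiH3, O2 (1 atm), THF, rt
Reagents that add atoms: dioxygen, O=O
Why: In the Mukaiyama hydration a cobalt hydride transfers a hydrogen atom to C3, the resulting C4 radical is benzylic to the electron-rich ring A and is trapped by O2, and reduction of the peroxide should give the Markovnikov alcohol, while C2 is untouched and the configuration of the new C4 carbinol does not matter because it is oxidised in step 10.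

Step 10
Reactants: 15 (2S,4RS)-5-(benzyloxy)-2-[2-(benzyloxy)-6-methoxyphenyl]-6,7,8-trimethoxychroman-4-ol
Product: 16 (S)-5-(benzyloxy)-2-[2-(benzyloxy)-6-methoxyphenyl]-6,7,8-trimethoxychroman-4-one
Conditions: Dess–Martin periodinane, pyridine, CH2Cl2, 0 °C → rt
Reagents that add atoms: none
Why: Dess–Martin oxidation of the benzylic secondary alcohol under buffered conditions should give the chromanone without forming the C3 enolate, whose β-elimination of the ring oxygen would open the pyranone and racemise C2, and both C4 epimers converge on one ketone.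

Step 11
Reactants: 16 (S)-5-(benzyloxy)-2-[2-(benzyloxy)-6-methoxyphenyl]-6,7,8-trimethoxychroman-4-one
Product: 17 (S)-5-hydroxy-2-(2-hydroxy-6-methoxyphenyl)-6,7,8-trimethoxychroman-4-one (CNP0215836.1)
Conditions: H2 (1 atm), 10% Pd/C, EtOAc, rt
Reagents that add atoms: none
Why: Catalytic hydrogenolysis cleaves both benzyl aryl ethers under neutral conditions and should leave the methyl ethers, the aryl ketone (deactivated by its ortho and para oxygens) and C2 untouched, and the freed C5 hydroxyl group hydrogen-bonds to the C4 carbonyl, which further stabilises the flavanone against ring opening.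

**Compound list**

1 | 1,2,3,4-tetramethoxybenzene | COc1ccc(OC)c(OC)c1OC | starting material
2 | (2,3,4,5-tetramethoxyphenyl)lithium | [Li]c1cc(OC)c(OC)c(OC)c1OC | intermediate (not isolated)
3 | lithium trimethoxy(2,3,4,5-tetramethoxyphenyl)borate | [Li+].CO[B-](OC)(OC)c1cc(OC)c(OC)c(OC)c1OC | intermediate (not isolated)
4 | 2,3,4,5-tetramethoxyphenol | Oc1cc(OC)c(OC)c(OC)c1OC | intermediate
5 | 2-hydroxy-3,4,5,6-tetramethoxybenzaldehyde | COc1c(O)c(C=O)c(OC)c(OC)c1OC | intermediate
6 | 2,6-dihydroxy-3,4,5-trimethoxybenzaldehyde | COc1c(O)c(C=O)c(O)c(OC)c1OC | intermediate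
7 | 2-(benzyloxy)-6-hydroxy-3,4,5-trimethoxybenzaldehyde | COc1c(O)c(C=O)c(OCc2ccccc2)c(OC)c1OC | intermediate
8 | 2-hydroxy-6-methoxybenzaldehyde | COc1cccc(O)c1C=O | starting material
9 | 2-(benzyloxy)-6-methoxybenzaldehyde | COc1cccc(OCc2ccccc2)c1C=O | intermediate
10 | (1,3-dioxolan-2-ylmethyl)triphenylphosphonium bromide | [Br-].C1COC(C[P+](c2ccccc2)(c2ccccc2)c2ccccc2)O1 | starting material
11 | 2-{2-[2-(benzyloxy)-6-methoxyphenyl]ethenyl}-1,3-dioxolane (E/Z mixture) | COc1cccc(OCc2ccccc2)c1C=CC1OCCO1 | intermediate (not isolated)
12 | (E)-3-[2-(benzyloxy)-6-methoxyphenyl]prop-2-enal | COc1cccc(OCc2ccccc2)c1/C=C/C=O | intermediate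
13 | (R)-5-(benzyloxy)-2-[2-(benzyloxy)-6-methoxyphenyl]-6,7,8-trimethoxy-2H-chromene-3-carbaldehyde | COc1cccc(OCc2ccccc2)c1[C@@H]1C(C=O)=Cc2c(OCc3ccccc3)c(OC)c(OC)c(OC)c2O1 | intermediate
14 | (S)-5-(benzyloxy)-2-[2-(benzyloxy)-6-methoxyphenyl]-6,7,8-trimethoxy-2H-chromene | COc1cccc(OCc2ccccc2)c1[C@@H]1C=Cc2c(OCc3ccccc3)c(OC)c(OC)c(OC)c2O1 | intermediate
15 | (2S,4RS)-5-(benzyloxy)-2-[2-(benzyloxy)-6-methoxyphenyl]-6,7,8-trimethoxychroman-4-ol | COc1cccc(OCc2ccccc2)c1[C@@H]1CC(O)c2c(OCc3ccccc3)c(OC)c(OC)c(OC)c2O1 | intermediate
16 | (S)-5-(benzyloxy)-2-[2-(benzyloxy)-6-methoxyphenyl]-6,7,8-trimethoxychroman-4-one | COc1cccc(OCc2ccccc2)c1[C@@H]1CC(=O)c2c(OCc3ccccc3)c(OC)c(OC)c(OC)c2O1 | intermediate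
17 | (S)-5-hydroxy-2-(2-hydroxy-6-methoxyphenyl)-6,7,8-trimethoxychroman-4-one | COc1cccc(O)c1[C@@H]1CC(=O)c2c(O)c(OC)c(OC)c(OC)c2O1 | target

**Step count**

Total: 11 steps. Longest linear sequence: 9 steps (steps 1, 2, 3, 4, 7, 8, 9, 10, 11).

**Steps most likely to fail**

Step 7. The β-carbon of 12 is flanked by two ortho alkoxy groups and the formyl group of 7 by OH and OBn, so iminium formation, conjugate addition and aldol closure may all be slow. The oxa-Michael adduct then has time to revert, which would lower both conversion and enantioselectivity. The fallback forms the same two bonds without asymmetric induction and separates the enantiomers. It sets out from 7 and 12, which are condensed with pyrrolidine and benzoic acid in DMSO (a small achiral amine that tolerates the hindered enal) to give racemic 5-(benzyloxy)-2-[2-(benzyloxy)-6-methoxyphenyl]-6,7,8-trimethoxy-2H-chromene-3-carbaldehyde F1. Preparative HPLC on a polysaccharide chiral stationary phase then separates the (R)-enantiomer, which is 13 and rejoins the route there, from (S)-5-(benzyloxy)-2-[2-(benzyloxy)-6-methoxyphenyl]-6,7,8-trimethoxy-2H-chromene-3-carbaldehyde F2, which is set aside.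

Step 8. At the temperature needed for CO extrusion the 2H-pyran may undergo thermal 6π ring opening to an ortho-quinone methide and reclose, eroding configurational purity at C2, and de-insertion from the hindered alkenyl acyl rhodium species may be slow. The fallback removes the extra carbon as CO2 after C4 is oxygenated and needs no step above about 40 °C. It sets out from 13. Luche reduction (NaBH4, CeCl3·7H2O, MeOH, 0 °C) should give {(S)-5-(benzyloxy)-2-[2-(benzyloxy)-6-methoxyphenyl]-6,7,8-trimethoxy-2H-chromen-3-yl}methanol F3. Mukaiyama hydration under the conditions of step 9 (hydrogen to C3, oxygen to benzylic C4) should give (2S)-5-(benzyloxy)-2-[2-(benzyloxy)-6-methoxyphenyl]-3-(hydroxymethyl)-6,7,8-trimethoxychroman-4-ol F4 as a mixture at C3 and C4. Oxidation of both carbinols with TEMPO and PhI(OAc)2 in aqueous MeCN should give (2S)-5-(benzyloxy)-2-[2-(benzyloxy)-6-methoxyphenyl]-6,7,8-trimethoxy-4-oxochroman-3-carboxylic acid F5. This β-keto acid loses CO2 on gentle warming through its enol, without a free enolate, and the sequence comes back to the route at 16.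

Step 9. Hydrogen-atom abstraction from the doubly activated C2–H may compete, the benzylic radical may be reduced (net hydrogenation to the flavan) instead of capturing O2, and the very electron-rich benzylic alcohol may ionise during isolation. The fallback replaces radical chemistry by polar palladium chemistry and sets out from 14. Wacker oxidation (PdCl2 cat., CuCl, O2, DMF/H2O, rt) should place oxygen at C4, the carbon that is benzylic to ring A and distal to the inductively withdrawing C2–O1 bond. β-Hydride elimination and tautomerisation then give the ketone directly, so the sequence comes back at 16 and passes over 15; it makes no new compound.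

**Further compounds**

F1 | step 7 | racemic 5-(benzyloxy)-2-[2-(benzyloxy)-6-methoxyphenyl]-6,7,8-trimethoxy-2H-chromene-3-carbaldehyde | COc1cccc(OCc2ccccc2)c1C1C(C=O)=Cc2c(OCc3ccccc3)c(OC)c(OC)c(OC)c2O1
F2 | step 7 | (S)-5-(benzyloxy)-2-[2-(benzyloxy)-6-methoxyphenyl]-6,7,8-trimethoxy-2H-chromene-3-carbaldehyde | COc1cccc(OCc2ccccc2)c1[C@H]1C(C=O)=Cc2c(OCc3ccccc3)c(OC)c(OC)c(OC)c2O1
F3 | step 8 | {(S)-5-(benzyloxy)-2-[2-(benzyloxy)-6-methoxyphenyl]-6,7,8-trimethoxy-2H-chromen-3-yl}methanol | COc1cccc(OCc2ccccc2)c1[C@@H]1C(CO)=Cc2c(OCc3ccccc3)c(OC)c(OC)c(OC)c2O1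
F4 | step 8 | (2S)-5-(benzyloxy)-2-[2-(benzyloxy)-6-methoxyphenyl]-3-(hydroxymethyl)-6,7,8-trimethoxychroman-4-ol (mixture at C3 and C4) | COc1cccc(OCc2ccccc2)c1[C@@H]1C(CO)C(O)c2c(OCc3ccccc3)c(OC)c(OC)c(OC)c2O1
F5 | step 8 | (2S)-5-(benzyloxy)-2-[2-(benzyloxy)-6-methoxyphenyl]-6,7,8-trimethoxy-4-oxochroman-3-carboxylic acid (mixture at C3) | COc1cccc(OCc2ccccc2)c1[C@@H]1C(C(O)=O)C(=O)c2c(OCc3ccccc3)c(OC)c(OC)c(OC)c2O1
F0 | step 9 | none | none
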